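**Retrosynthetic overview**

1. The target is an ent-labd-7-ene (labdane numbering throughout): ring A carries the equatorial C2 hydroxyl, quaternary C4 (methyl and axial CH2OAc, C19) and quaternary C10 (C20); ring B is C5–C6–C7=C8–C9–C10; C9 bears the C11–C15 acid chain with the C13 methyl. The C2 alcohol comes from a C2 ketone by thermodynamic reduction, the C15 acid and C19 acetate from protected alcohols.
2. Ring B is opened at C7=C8: ring-closing metathesis of a C8 isopropenyl group with a C5 allyl group.
3. Feature on which the route rests: quaternary C10 is the β-carbon of the C2 carbonyl (through C1) and is bonded to C9, and C9 with C8/C17 and C11–C16 is exactly the 2-methylalk-2-enyl end and backbone of (R)-citronellol. The C9–C10 bond is therefore cut as a Hosomi–Sakurai conjugate allylation of a ring A 3-methylcyclohexenone by a citronellol-derived (E)-allylsilane, which creates C10 and C9 together.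
4. The ring A enone comes from 3-ethoxycyclohex-2-enone: catalytic asymmetric α′-allylation (C5), Stork–Danheiser introduction of C19, methyl cuprate at C4, then C20 by a second cuprate addition with re-dehydrogenation.
5. Ring order: ring A is bought, ring B is closed last.

Key step: step 13

Remark: one calibration run settles which enantiomer of the chiral ligand is used in step 2.

**Ring A fragment**

Step 1
Reactants: 1 3-ethoxycyclohex-2-en-1-one; 2 allyl chloroformate
Product: 4 allyl 5-ethoxycyclohexa-1,5-dien-1-yl carbonate, via lithium 5-ethoxycyclohexa-1,5-dien-1-olate 3 (not isolated)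
Conditions: LiN(i-Pr)2, TMEDA, THF, −78 °C; then 2, −78 °C
Reagents that add atoms: none
Why: Kinetic α′-deprotonation of the vinylogous ester gives the cross-conjugated lithium dienolate, which the hard chloroformate acylates on oxygen (enol carbonate formation); no stereocentre is formed.

Step 2
Reactants: 4 allyl 5-ethoxycyclohexa-1,5-dien-1-yl carbonate
Product: 5 (R)-6-allyl-3-ethoxycyclohex-2-en-1-one
Conditions: Pd2(dba)3·CHCl3 (2.5 mol %), ANDEN-phenyl Trost ligand (5.5 mol %; the enantiomer that gives (R)-5), 1,4-dioxane, rt
Reagents that add atoms: none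
Why: Zerovalent palladium ionises the allyl carbonate, CO2 is lost and the ligand-bound π-allyl cation recombines with the dienolate at its only nucleophilic carbon (decarboxylative asymmetric allylic alkylation of an allyl enol carbonate), the chiral pocket choosing the enolate face and so setting the future C5; dioxane limits the proton transfer that would racemise or over-allylate.

Step 3
Reactants: 6 (tributylstannyl)methanol
Product: 7 tributyl[(4-methoxybenzyloxy)methyl]stannane
Conditions: NaH, PMBCl, Bu4NI (cat.), THF/DMF, 0 °C to rt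
Reagents that add atoms: 4-methoxybenzyl chloride, COc1ccc(CCl)cc1
Why: Williamson etherification of the sodium alkoxide with the activated benzylic chloride gives the precursor of the C19 carbanion; no stereocentre is involved.

Step 4
Reactants: 7 tributyl[(4-methoxybenzyloxy)methyl]stannane; 5 (R)-6-allyl-3-ethoxycyclohex-2-en-1-one
Product: 10 (R)-4-allyl-3-[(4-methoxybenzyloxy)methyl]cyclohex-2-en-1-one, via [(4-methoxybenzyloxy)methyl]lithium 8 (not isolated), via tertiary carbinol adduct 9 (not isolated)
Conditions: 7, n-BuLi, THF, −78 °C; then 5, −78 °C; then 1 M HCl, THF, 0 °C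
Reagents that add atoms: water, O
Why: Tin–lithium exchange gives the α-alkoxymethyllithium, which adds 1,2 to the vinylogous ester carbonyl, and mild acid hydrolysis of the enol ether with loss of water and ethanol transposes the carbonyl (Stork–Danheiser sequence); the allyl-bearing centre is not touched and becomes the γ-carbon of the new enone (labdane C5), the acid being kept cold and brief so that it does not epimerise through the dienol.

Step 5
Reactants: 10 (R)-4-allyl-3-[(4-methoxybenzyloxy)methyl]cyclohex-2-en-1-one
Product: 12 (3R,4R)-4-allyl-3-[(4-methoxybenzyloxy)methyl]-3-methylcyclohexan-1-one, via trimethylsilyl enol ether 11 (not isolated)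
Conditions: Me2CuLi (from MeLi, CuI), TMSCl, THF, −78 to −20 °C; then 1 M HCl, 0 °C
Reagents that add atoms: lithium dimethylcuprate, [Li+].C[Cu-]C
Why: TMSCl-accelerated conjugate addition of the Gilman reagent to the β,β-disubstituted enone creates quaternary C4; the neighbouring allyl group sits pseudoaxial to escape A(1,2) strain with the CH2OPMB arm, so methyl enters axially on the opposite face and CH2OPMB ends up cis to the allyl group.

Step 6
Reactants: 12 (3R,4R)-4-allyl-3-[(4-methoxybenzyloxy)methyl]-3-methylcyclohexan-1-one
Product: 16 (4S,5R)-4-allyl-5-[(4-methoxybenzyloxy)methyl]-5-methylcyclohex-2-en-1-one, via lithium enolate 13 (not isolated), via α-phenylselanyl ketone 14 (not isolated), via selenoxide 15 (not isolated)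
Conditions: LiN(i-Pr)2, THF, −78 °C; PhSeBr, −78 °C; then H2O2, pyridine, CH2Cl2, 0 °C to rt
Reagents that add atoms: none
Why: The amide base removes a proton from the less hindered α-methylene C1 (remote from quaternary C4), the enolate is selenenylated and the selenoxide eliminates syn towards C10, the only β-hydrogens available (Reich selenoxide dehydrogenation); this is preferred to a divalent palladium enolate, which with the allyl group 1,3 to C1 could cyclise onto the alkene, and no stereocentre changes.

Step 7
Reactants: 16 (4S,5R)-4-allyl-5-[(4-methoxybenzyloxy)methyl]-5-methylcyclohex-2-en-1-one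
Product: 17 trimethylsilyl enol ether of the C10-methyl adduct (C1=C2 enol silane)
Conditions: Me2CuLi (from MeLi, CuI), TMSCl, Et3N, THF, −78 °C; cold NaHCO3/pentane work-up
Reagents that add atoms: lithium dimethylcuprate, [Li+].C[Cu-]C; chlorotrimethylsilane, C[Si](C)(C)Cl
Why: Cuprate conjugate addition places the C20 methyl on C10 and TMSCl traps the enolate regiospecifically as the C1=C2 enol silane; the configuration of the new tertiary centre (expected trans to the allyl group) is of no consequence because it is erased in step 8.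

Step 8
Reactants: 17 trimethylsilyl enol ether of the C10-methyl adduct
Product: 20 (4S,5R)-4-allyl-5-[(4-methoxybenzyloxy)methyl]-3,5-dimethylcyclohex-2-en-1-one, via α-phenylselanyl ketone 18 (not isolated), via selenoxide 19 (not isolated)
Conditions: PhSeCl (1.0 equiv), CH2Cl2, −78 °C; then H2O2, pyridine, CH2Cl2, 0 °C to rt
Reagents that add atoms: none
Why: The electron-rich enol silane is selenenylated at C1 much faster than the isolated alkene, and syn elimination of the selenoxide can only use the C10 hydrogen, giving the β-methyl enone (selenoxide dehydrogenation); C4 and C5 are untouched.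

**Side-chain fragment**

Step 9
Reactants: 21 (R)-citronellol
Product: 22 (R)-citronellol tert-butyldiphenylsilyl ether
Conditions: TBDPSCl, imidazole, DMF, rt
Reagents that add atoms: tert-butyl(chloro)diphenylsilane, CC(C)(C)[Si](Cl)(c1ccccc1)c1ccccc1
Why: Imidazole-mediated silylation of the primary alcohol gives an ether that survives SeO2, palladium catalysis, TiCl4 at low temperature and DDQ; C13 is carried unchanged from the chiral pool.

Step 10
Reactants: 22 (R)-citronellol tert-butyldiphenylsilyl ether
Product: 23 (2E,6R)-8-(tert-butyldiphenylsilyloxy)-2,6-dimethyloct-2-en-1-ol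
Conditions: SeO2 (cat.), t-BuOOH, salicylic acid (cat.), CH2Cl2, rt
Reagents that add atoms: selenium dioxide (oxygen carrier), O=[Se]=O; tert-butyl hydroperoxide (terminal oxidant), CC(C)(C)OO
Why: Ene reaction of SeO2 at the (E)-methyl group followed by [2,3]-sigmatropic shift (Sharpless catalytic allylic oxidation) gives the (E)-allylic alcohol selectively; the remote stereocentre is not affected.

Step 11
Reactants: 23 (2E,6R)-8-(tert-butyldiphenylsilyloxy)-2,6-dimethyloct-2-en-1-ol
Product: 24 (2E,6R)-8-(tert-butyldiphenylsilyloxy)-2,6-dimethyloct-2-en-1-yl acetate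
Conditions: Ac2O, pyridine, DMAP (cat.), CH2Cl2, 0 °C
Reagents that add atoms: acetic anhydride, CC(=O)OC(C)=O
Why: Standard DMAP-catalysed acylation turns the allylic alcohol into a leaving group for π-allyl formation; no stereochemical change.

Step 12
Reactants: 24 (2E,6R)-8-(tert-butyldiphenylsilyloxy)-2,6-dimethyloct-2-en-1-yl acetate
Product: 25 [(2E,6R)-8-(tert-butyldiphenylsilyloxy)-2,6-dimethyloct-2-en-1-yl]trimethylsilane
Conditions: Me3SiSiMe3, Pd(dba)2 (3 mol %), LiCl, DMF, 100 °C
Reagents that add atoms: hexamethyldisilane, C[Si](C)(C)[Si](C)(C)C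
Why: Zerovalent palladium ionises the allylic acetate, the disilane transfers a silyl group to palladium and reductive elimination places silicon at the unhindered primary terminus of the syn π-allyl complex with retention of the E geometry (palladium-catalysed allylic silylation).

**Union and end game**

Step 13
Reactants: 20 (4S,5R)-4-allyl-5-[(4-methoxybenzyloxy)methyl]-3,5-dimethylcyclohex-2-en-1-one; 25 [(2E,6R)-8-(tert-butyldiphenylsilyloxy)-2,6-dimethyloct-2-en-1-yl]trimethylsilane
Product: 27 seco-ring-B diene ketone (C9–C10 bond formed; C8 isopropenyl; C5 allyl), via trichlorotitanium enolate 26 (not isolated)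
Conditions: TiCl4 (1.2 equiv), 25 (1.5 equiv), CH2Cl2, −78 °C; aq NaHCO3 quench
Reagents that add atoms: none
Why: TiCl4 binds the C2 carbonyl of 20 and the γ-carbon of the allylsilane (the CH that becomes C9) attacks the β-carbon C10 in an anti SE2′ sense; the β-silyl tertiary cation at C8 then loses the silyl group as Me3SiCl to unveil the C8 isopropenyl alkene, and the titanium enolate 26 is protonated on work-up (Hosomi–Sakurai conjugate allylation, the established way to build quaternary carbons on β,β-disubstituted cyclohexenones of the isophorone type). No ring is closed here; only the C9–C10 σ bond forms, and the product carries the two alkenes for the six-membered metathesis closure of ring B in step 14. C10 is controlled by the C5 allyl group: in the reactive half-chair it is pseudoaxial to avoid A(1,2) strain with the C10 methyl, so the stereoelectronically preferred axial attack comes from the opposite face and C9 ends up trans to C6, as the trans ring fusion requires. C9 is controlled by simple diastereoselection of the (E)-silane in an open transition state with C8=C9 anti to C1=C10, the small C9 hydrogen over ring A (where the axial C18 methyl leaves no room for more) and the C11 chain in the open sector beside C20, which corresponds to the required 9R configuration. The step therefore needs face selectivity at C10, secured by the fixed C5 substituent, and one topicity at C9, which is the less certain element and is covered by the fallback. The PMB and TBDPS ethers and the terminal alkene should tolerate TiCl4 at −78 °C for the short reaction time, and C13 is a spectator.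

Step 14
Reactants: 27 seco-ring-B diene ketone
Product: 28 19-(4-methoxybenzyloxy)-15-(tert-butyldiphenylsilyloxy)labd-7-en-2-one (ent series)
Conditions: second-generation Hoveyda–Grubbs catalyst (5–10 mol %), toluene, 80 °C
Reagents that add atoms: none
Why: Ring-closing metathesis between the monosubstituted allyl alkene and the 1,1-disubstituted isopropenyl alkene closes the six-membered ring B with loss of ethylene and fixes the alkene at C7=C8 without regioisomers; the trans relationship of the two arms set in steps 2 and 13 becomes the trans ring fusion.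

Step 15
Reactants: 28 19-(4-methoxybenzyloxy)-15-(tert-butyldiphenylsilyloxy)labd-7-en-2-one
Product: 29 19-hydroxy-15-(tert-butyldiphenylsilyloxy)labd-7-en-2-one
Conditions: DDQ, CH2Cl2/pH 7 buffer, 0 °C
Reagents that add atoms: none
Why: Oxidative cleavage of the electron-rich PMB ether through its benzylic oxocarbenium ion (DDQ deprotection) leaves the silyl ether, ketone and trisubstituted alkene untouched.

Step 16
Reactants: 29 19-hydroxy-15-(tert-butyldiphenylsilyloxy)labd-7-en-2-one
Product: 30 19-acetoxy-15-(tert-butyldiphenylsilyloxy)labd-7-en-2-one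
Conditions: Ac2O, pyridine, DMAP (cat.), CH2Cl2, rt
Reagents that add atoms: acetic anhydride, CC(=O)OC(C)=O
Why: With C2 still a ketone the neopentyl C19 hydroxyl is the only acylable group (DMAP-catalysed acetylation), and any bridged hemiketal between the axial C19 hydroxyl and C2 is drained through its open form.

Step 17
Reactants: 30 19-acetoxy-15-(tert-butyldiphenylsilyloxy)labd-7-en-2-one
Product: 31 19-acetoxy-15-hydroxylabd-7-en-2-one
Conditions: HF·pyridine, pyridine, THF, 0 °C to rt
Reagents that add atoms: none
Why: Buffered fluoride cleaves the primary silyl ether (desilylation driven by the Si–F bond) without touching the acetate or adding HF to the trisubstituted alkene.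

Step 18
Reactants: 31 19-acetoxy-15-hydroxylabd-7-en-2-one
Product: 33 19-acetoxy-2-oxolabd-7-en-15-oic acid, via 19-acetoxy-2-oxolabd-7-en-15-al 32 (not isolated)
Conditions: TEMPO (cat.), PhI(OAc)2 (2.2 equiv), MeCN/H2O, rt
Reagents that add atoms: water, O
Why: Oxoammonium-mediated oxidation takes the primary alcohol to the aldehyde, whose hydrate is oxidised on to the acid (TEMPO/PhI(OAc)2 oxidation in aqueous acetonitrile); C13 is β to the new carbonyl and cannot epimerise.

Step 19
Reactants: 33 19-acetoxy-2-oxolabd-7-en-15-oic acid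
Product: 34 target CNP0162900.1
Conditions: SmI2 (5 equiv), i-PrOH, THF, 0 °C to rt
Reagents that add atoms: none
Why: Single-electron reduction by SmI2 passes through the ketyl and its carbanion, whose protonation gives the more stable carbinol with the C2 oxygen equatorial, since an axial oxygen would be syn-axial to both C20 and the C19 arm (thermodynamic, dissolving-metal-type ketone reduction); kinetic borohydride delivery from the open equatorial side would give the axial epimer instead, and without amine or HMPA activation the acetate, the acid and the alkene should not be reduced.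

**Compound list**

1 | 3-ethoxycyclohex-2-en-1-one | CCOC1=CC(=O)CCC1 | starting material
2 | allyl chloroformate | C=CCOC(=O)Cl | starting material
3 | lithium 5-ethoxycyclohexa-1,5-dien-1-olate | [Li+].[O-]C1=CCCC(OCC)=C1 | intermediate
4 | allyl 5-ethoxycyclohexa-1,5-dien-1-yl carbonate | C=CCOC(=O)OC1=CCCC(OCC)=C1 | intermediate
5 | (R)-6-allyl-3-ethoxycyclohex-2-en-1-one | CCOC1=CC(=O)[C@@H](CC=C)CC1 | intermediate
6 | (tributylstannyl)methanol | CCCC[Sn](CCCC)(CCCC)CO | starting material
7 | tributyl[(4-methoxybenzyloxy)methyl]stannane | CCCC[Sn](CCCC)(CCCC)COCc1ccc(OC)cc1 | intermediate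
8 | [(4-methoxybenzyloxy)methyl]lithium | [Li]COCc1ccc(OC)cc1 | intermediate
9 | (6R)-6-allyl-3-ethoxy-1-[(4-methoxybenzyloxy)methyl]cyclohex-2-en-1-ol, both carbinol epimers | CCOC1=CC(O)(COCc2ccc(OC)cc2)[C@@H](CC=C)CC1 | intermediate
10 | (R)-4-allyl-3-[(4-methoxybenzyloxy)methyl]cyclohex-2-en-1-one | COc1ccc(COCC2=CC(=O)CC[C@@H]2CC=C)cc1 | intermediate
11 | trimethylsilyl enol ether of 12 (enol double bond towards the quaternary carbon; stereocentres as in 12) | COc1ccc(COC[C@]2(C)C=C(O[Si](C)(C)C)CC[C@@H]2CC=C)cc1 | intermediate
12 | (3R,4R)-4-allyl-3-[(4-methoxybenzyloxy)methyl]-3-methylcyclohexan-1-one (allyl cis to CH2OPMB) | COc1ccc(COC[C@]2(C)CC(=O)CC[C@@H]2CC=C)cc1 | intermediate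
13 | kinetic lithium enolate of 12 (enolate double bond C1=C2, labdane numbering) | [Li+].COc1ccc(COC[C@]2(C)CC([O-])=CC[C@@H]2CC=C)cc1 | intermediate
14 | 2-(phenylselanyl) derivative of ketone 12 (selenium on labdane C1, both epimers) | COc1ccc(COC[C@]2(C)CC(=O)C([Se]c3ccccc3)C[C@@H]2CC=C)cc1 | intermediate
15 | selenoxide of 14 | COc1ccc(COC[C@]2(C)CC(=O)C([Se](=O)c3ccccc3)C[C@@H]2CC=C)cc1 | intermediate
16 | (4S,5R)-4-allyl-5-[(4-methoxybenzyloxy)methyl]-5-methylcyclohex-2-en-1-one | COc1ccc(COC[C@]2(C)CC(=O)C=C[C@@H]2CC=C)cc1 | intermediate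
17 | trimethylsilyl enol ether of the 3-methyl adduct of 16 (enol C1=C2; new methyl trans to allyl) | COc1ccc(COC[C@]2(C)CC(O[Si](C)(C)C)=C[C@@H](C)[C@@H]2CC=C)cc1 | intermediate
18 | α-(phenylselanyl) ketone from 17 (selenium on labdane C1, both epimers) | COc1ccc(COC[C@]2(C)CC(=O)C([Se]c3ccccc3)[C@@H](C)[C@@H]2CC=C)cc1 | intermediate
19 | selenoxide of 18 | COc1ccc(COC[C@]2(C)CC(=O)C([Se](=O)c3ccccc3)[C@@H](C)[C@@H]2CC=C)cc1 | intermediate
20 | (4S,5R)-4-allyl-5-[(4-methoxybenzyloxy)methyl]-3,5-dimethylcyclohex-2-en-1-one (ring A enone; allyl cis to CH2OPMB) | COc1ccc(COC[C@]2(C)CC(=O)C=C(C)[C@@H]2CC=C)cc1 | intermediate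
21 | (R)-citronellol | CC(C)=CCC[C@@H](C)CCO | starting material
22 | tert-butyl{[(3R)-3,7-dimethyloct-6-en-1-yl]oxy}diphenylsilane | CC(C)=CCC[C@@H](C)CCO[Si](c1ccccc1)(c1ccccc1)C(C)(C)C | intermediate
23 | (2E,6R)-8-(tert-butyldiphenylsilyloxy)-2,6-dimethyloct-2-en-1-ol | OC/C(C)=C/CC[C@@H](C)CCO[Si](c1ccccc1)(c1ccccc1)C(C)(C)C | intermediate
24 | (2E,6R)-8-(tert-butyldiphenylsilyloxy)-2,6-dimethyloct-2-en-1-yl acetate | CC(=O)OC/C(C)=C/CC[C@@H](C)CCO[Si](c1ccccc1)(c1ccccc1)C(C)(C)C | intermediate
25 | [(2E,6R)-8-(tert-butyldiphenylsilyloxy)-2,6-dimethyloct-2-en-1-yl]trimethylsilane | C[Si](C)(C)C/C(C)=C/CC[C@@H](C)CCO[Si](c1ccccc1)(c1ccccc1)C(C)(C)C | intermediate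
26 | trichlorotitanium enolate (C1=C2) of 27 | COc1ccc(COC[C@]2(C)CC(O[Ti](Cl)(Cl)Cl)=C[C@@](C)([C@H](CC[C@@H](C)CCO[Si](c3ccccc3)(c3ccccc3)C(C)(C)C)C(C)=C)[C@@H]2CC=C)cc1 | intermediate
27 | seco-ring-B ketone: ring A 2-ketone with C10 bearing C20 and the C9 chain [CH(isopropenyl)CH2CH2CH(CH3)CH2CH2OTBDPS], C5 allyl trans to C9, C4 methyl and CH2OPMB (cis to allyl); labdane-numbered centres 4R,5S,9R,10S,13R | COc1ccc(COC[C@]2(C)CC(=O)C[C@@](C)([C@H](CC[C@@H](C)CCO[Si](c3ccccc3)(c3ccccc3)C(C)(C)C)C(C)=C)[C@@H]2CC=C)cc1 | intermediate
28 | (4R,5S,9R,10S,13R)-19-(4-methoxybenzyloxy)-15-(tert-butyldiphenylsilyloxy)labd-7-en-2-one | COc1ccc(COC[C@]2(C)CC(=O)C[C@@]3(C)[C@H](CC[C@@H](C)CCO[Si](c4ccccc4)(c4ccccc4)C(C)(C)C)C(C)=CC[C@H]23)cc1 | intermediate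
29 | (4R,5S,9R,10S,13R)-19-hydroxy-15-(tert-butyldiphenylsilyloxy)labd-7-en-2-one | OC[C@]1(C)CC(=O)C[C@@]2(C)[C@H](CC[C@@H](C)CCO[Si](c3ccccc3)(c3ccccc3)C(C)(C)C)C(C)=CC[C@H]12 | intermediate
30 | (4R,5S,9R,10S,13R)-19-acetoxy-15-(tert-butyldiphenylsilyloxy)labd-7-en-2-one | CC(=O)OC[C@]1(C)CC(=O)C[C@@]2(C)[C@H](CC[C@@H](C)CCO[Si](c3ccccc3)(c3ccccc3)C(C)(C)C)C(C)=CC[C@H]12 | intermediate
31 | (4R,5S,9R,10S,13R)-19-acetoxy-15-hydroxylabd-7-en-2-one | CC(=O)OC[C@]1(C)CC(=O)C[C@@]2(C)[C@H](CC[C@@H](C)CCO)C(C)=CC[C@H]12 | intermediate
32 | (4R,5S,9R,10S,13R)-19-acetoxy-2-oxolabd-7-en-15-al | CC(=O)OC[C@]1(C)CC(=O)C[C@@]2(C)[C@H](CC[C@@H](C)CC=O)C(C)=CC[C@H]12 | intermediate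
33 | (4R,5S,9R,10S,13R)-19-acetoxy-2-oxolabd-7-en-15-oic acid | CC(=O)OC[C@]1(C)CC(=O)C[C@@]2(C)[C@H](CC[C@@H](C)CC(=O)O)C(C)=CC[C@H]12 | intermediate
34 | CNP0162900.1, (2S,4R,5S,9R,10S,13R)-19-acetoxy-2-hydroxylabd-7-en-15-oic acid (2-OH equatorial, trans to C19 and C20) | CC(=O)OC[C@]1(C)C[C@@H](O)C[C@@]2(C)[C@H](CC[C@@H](C)CC(=O)O)C(C)=CC[C@H]12 | target

**Step count**

Total: 19 steps. Longest linear sequence: 14 steps (steps 1, 2, 4–8, 13–19).

**Steps most likely to fail**

Step 13 (conjugate allylation). The bond is made between a β-carbon flanked by a branched C5 and a γ-substituted silane, with the axial C18 methyl syn to the incoming nucleophile. Addition may therefore be slow enough for protodesilylation or 1,2-addition to compete. Acyclic control at C9 may be low, or attack may leak to the other C10 face. Fallback, setting out from 20 and 23 and returning at 27: alcohol 23 is converted (MsCl, LiCl, collidine, DMF, 0 °C) into the (2E,6R)-allylic chloride F1. Reactive barium (from BaI2 and lithium biphenylide, THF, −78 °C) turns it into the allylbarium chloride F2, which is known to add to carbonyl groups at its unsubstituted α-terminus with retention of alkene geometry. Addition to the C2 carbonyl of 20 gives the tertiary bis-allylic alcohol F3. KH and 18-crown-6 in THF (0 °C to rt) then trigger an anionic oxy-Cope rearrangement, and aqueous quench gives 27. The [3,3] shift is suprafacial across ring A and passes through a cyclic array, so the C10 face follows from the carbinol configuration and C9 from the alkene geometry; the (E)- or (Z)-chloride can be chosen accordingly.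

Step 2 (asymmetric allylation to a tertiary α′-centre). Proton exchange between the product and the palladium enolate may erode the enantiomeric purity or lead to double allylation, and the ligand may discriminate the unsubstituted dienolate faces only moderately. Fallback, setting out from 1 and returning at 5: the lithium dienolate 3 is alkylated directly with allyl bromide (THF, −78 °C) to racemic 6-allyl-3-ethoxycyclohex-2-en-1-one F4. This is resolved by preparative chromatography on a chiral stationary phase to give 5.

Step 19 (thermodynamic reduction). Electron transfer to the hindered dialkyl ketone may be sluggish, protonation may occur under kinetic rather than thermodynamic control and give the axial epimer, and forcing additives could attack the acetate. Fallback, setting out from 30 and returning at 34: NaBH4 (MeOH, 0 °C) attacks from the open equatorial side and gives the axial 2-epi alcohol F5. Mitsunobu inversion with chloroacetic acid (PPh3, DIAD, toluene) gives the equatorial chloroacetate F6. Thiourea (NaHCO3, EtOH, 50 °C) removes the chloroacetyl group selectively to give the equatorial alcohol F7. Buffered HF·pyridine gives the diol F8. TEMPO/PhI(OAc)2 in aqueous MeCN, which is selective for primary alcohols, then oxidises C15 through to the acid 34.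

**Further compounds**

F1 | step 13 | tert-butyl{[(3R,6E)-8-chloro-3,7-dimethyloct-6-en-1-yl]oxy}diphenylsilane | ClC/C(C)=C/CC[C@@H](C)CCO[Si](c1ccccc1)(c1ccccc1)C(C)(C)C
F2 | step 13 | allylbarium chloride from F1 | Cl[Ba]C/C(C)=C/CC[C@@H](C)CCO[Si](c1ccccc1)(c1ccccc1)C(C)(C)C
F3 | step 13 | tertiary bis-allylic alcohol: 1,2-adduct of F2 to the C2 carbonyl of 20 (side chain on the ring face of C18, anti to the C5 allyl) | COc1ccc(COC[C@]2(C)C[C@@](O)(C/C(C)=C/CC[C@@H](C)CCO[Si](c3ccccc3)(c3ccccc3)C(C)(C)C)C=C(C)[C@@H]2CC=C)cc1
F4 | step 2 | racemic 6-allyl-3-ethoxycyclohex-2-en-1-one | CCOC1=CC(=O)C(CC=C)CC1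
F5 | step 19 | 2-epi (axial) alcohol: 19-acetoxy-2-hydroxy-15-(tert-butyldiphenylsilyloxy)labd-7-ene, OH cis to C19 and C20 | CC(=O)OC[C@]1(C)C[C@H](O)C[C@@]2(C)[C@H](CC[C@@H](C)CCO[Si](c3ccccc3)(c3ccccc3)C(C)(C)C)C(C)=CC[C@H]12
F6 | step 19 | equatorial C2 chloroacetate of the 19-acetoxy-15-silyloxy labdene | CC(=O)OC[C@]1(C)C[C@@H](OC(=O)CCl)C[C@@]2(C)[C@H](CC[C@@H](C)CCO[Si](c3ccccc3)(c3ccccc3)C(C)(C)C)C(C)=CC[C@H]12
F7 | step 19 | equatorial alcohol: 19-acetoxy-2-hydroxy-15-(tert-butyldiphenylsilyloxy)labd-7-ene, OH trans to C19 and C20 | CC(=O)OC[C@]1(C)C[C@@H](O)C[C@@]2(C)[C@H](CC[C@@H](C)CCO[Si](c3ccccc3)(c3ccccc3)C(C)(C)C)C(C)=CC[C@H]12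
F8 | step 19 | 19-acetoxylabd-7-ene-2,15-diol (2-OH equatorial) | CC(=O)OC[C@]1(C)C[C@@H](O)C[C@@]2(C)[C@H](CC[C@@H](C)CCO)C(C)=CC[C@H]12
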